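**Retrosynthetic overview**

1. Structural feature: in the carbocycle C1–C6 with its exocyclic C7, the chain C7–C1–C2–C3–C4–C5 is the carbon chain C1–C6 of D-glucose. C2 (S) and C3 (R) are glucose C3 and C4 unchanged. C7 lies on the ring face of the C3 oxygen, opposite the cis C1/C2 diol.
2. Endgame: 22 ⇒ enone 21 (BCl3 debenzylation) ⇒ cyclohexene dibenzoate 19 (C6–H hydroxylation by SeO2, then oxidation) ⇒ acid 15 (reduction to C7H2OH, PMB removal, double benzoylation).
3. Key disconnection: 15 ⇒ vinyl gluconolactone 12 by Ireland–Claisen rearrangement. It makes C1–C6 and C4=C5, breaks C4–O, and passes the chirality of C4 to the quaternary C1.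
4. 12 ⇒ phenyl 1-thio-β-D-glucopyranoside 1 (anisylidene acetal, benzylation, reductive opening, C6 oxidation, methylenation, NBS hydrolysis, lactol oxidation). The S-phenyl anomeric mask comes off without acid, so the PMB ether survives.
5. Ring order: the pyranose ring is bought in 1, with a temporary dioxane in 3–5. It becomes the δ-lactone 12. The only carbocycle forms in step 8 at the expense of the lactone ring (six-membered to six-membered).

Key step: step 8

Assumption: 1 is taken as a purchasable thioglycoside; carbocycles carry zeylenone numbering (C1 tertiary carbinol carbon, C2 CHOH, C3 CHOBz, C4=C5, C6 ketone carbon, C7 exocyclic CH2) and sugars carry carbohydrate numbering.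

**Step 1**
Reactants: 1 phenyl 1-thio-β-D-glucopyranoside; 2 4-methoxybenzaldehyde dimethyl acetal
Product: 3 phenyl 4,6-O-[(R)-4-methoxybenzylidene]-1-thio-β-D-glucopyranoside
Conditions: CSA (cat.), MeCN, 50 °C, MeOH stripped off
Reagents that add atoms: 2, 4-methoxybenzaldehyde dimethyl acetal, COc1ccc(C(OC)OC)cc1
Why: Acid-catalysed transacetalisation under thermodynamic control picks the 4,6-diol because only it gives a trans-decalin-like 1,3-dioxane, and the new acetal carbon equilibrates to R with the aryl group equatorial.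

**Step 2**
Reactants: 3 phenyl 4,6-O-[(R)-4-methoxybenzylidene]-1-thio-β-D-glucopyranoside; 4 benzyl bromide
Product: 5 phenyl 2,3-di-O-benzyl-4,6-O-[(R)-4-methoxybenzylidene]-1-thio-β-D-glucopyranoside
Conditions: NaH, BnBr, TBAI (cat.), DMF, 0 °C → rt
Reagents that add atoms: 4, benzyl bromide, BrCc1ccccc1
Why: Williamson etherification of the two remaining secondary alkoxides, to which acetal and thioglycoside are inert and which touches no stereocentre.

**Step 3**
Reactants: 5 phenyl 2,3-di-O-benzyl-4,6-O-[(R)-4-methoxybenzylidene]-1-thio-β-D-glucopyranoside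
Product: 6 phenyl 2,3-di-O-benzyl-4-O-(4-methoxybenzyl)-1-thio-β-D-glucopyranoside (6-OH free)
Conditions: DIBAL-H (PhMe solution), CH2Cl2, −10 → 0 °C; Rochelle salt
Reagents that add atoms: none
Why: Regioselective reductive acetal opening, in which aluminium binds the less hindered O6, the C–O6 bond ionises to the anisyl-stabilised oxocarbenium ion on O4, and hydride delivery leaves PMB on O4 and the primary hydroxyl free.

**Step 4**
Reactants: 6 phenyl 2,3-di-O-benzyl-4-O-(4-methoxybenzyl)-1-thio-β-D-glucopyranoside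
Product: 7 phenyl 2,3-di-O-benzyl-4-O-(4-methoxybenzyl)-1-thio-β-D-gluco-hexodialdo-1,5-pyranoside (6-aldehyde)
Conditions: DMP, CH2Cl2, 0 °C → rt
Reagents that add atoms: none
Why: Dess–Martin oxidation runs without base, so the sulfide is spared and the epimerisable, elimination-prone C5 centre next to the new aldehyde is left alone.

**Step 5**
Reactants: 7 phenyl 2,3-di-O-benzyl-4-O-(4-methoxybenzyl)-1-thio-β-D-gluco-hexodialdo-1,5-pyranoside; 8 methyltriphenylphosphonium bromide
Product: 10 phenyl 2,3-di-O-benzyl-6,7-dideoxy-4-O-(4-methoxybenzyl)-1-thio-β-D-gluco-hept-6-enopyranoside, via methylenetriphenylphosphorane 9 (not isolated)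
Conditions: 8, n-BuLi, THF, 0 °C; then 7, −78 °C → rt
Reagents that add atoms: 8, methyltriphenylphosphonium bromide, C[P+](c1ccccc1)(c1ccccc1)c1ccccc1.[Br-]
Why: Wittig methylenation with the unstabilised ylide is fast at low temperature, so olefination should outrun enolisation of the aldehyde, and it is the standard entry to 6,7-dideoxy-hept-6-enopyranosides.

**Step 6**
Reactants: 10 phenyl 2,3-di-O-benzyl-6,7-dideoxy-4-O-(4-methoxybenzyl)-1-thio-β-D-gluco-hept-6-enopyranoside
Product: 11 2,3-di-O-benzyl-6,7-dideoxy-4-O-(4-methoxybenzyl)-D-gluco-hept-6-enopyranose (α/β lactol)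
Conditions: NBS, acetone–H2O (9:1), −15 °C, dark
Reagents that add atoms: water, O
Why: NBS hydrolysis of a thioglycoside (bromonium activation of sulfur) is much faster than attack on the vinyl group, which the allylic oxygen deactivates, and it runs near neutrality, whereas the hot mineral acid needed for an O-methyl glycoside would strip the PMB ether.

**Step 7**
Reactants: 11 2,3-di-O-benzyl-6,7-dideoxy-4-O-(4-methoxybenzyl)-D-gluco-hept-6-enopyranose
Product: 12 2,3-di-O-benzyl-6,7-dideoxy-4-O-(4-methoxybenzyl)-D-gluco-hept-6-enono-1,5-lactone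
Conditions: DMP, CH2Cl2, rt
Reagents that add atoms: none
Why: Dess–Martin oxidation of the lactol to the aldono-1,5-lactone uses no amine base, which matters because 2,3-dialkoxy gluconolactones lose the 3-alkoxy group by E1cB on contact with base.

**Step 8**
Reactants: 12 2,3-di-O-benzyl-6,7-dideoxy-4-O-(4-methoxybenzyl)-D-gluco-hept-6-enono-1,5-lactone
Product: 15 (1R,2S,3R)-1,2-bis(benzyloxy)-3-(4-methoxybenzyloxy)cyclohex-4-ene-1-carboxylic acid, via silyl ketene acetal 13 (not isolated), via trimethylsilyl ester 14 (not isolated)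
Conditions: TMSCl–Et3N (premixed), then LDA, THF, −100 → 0 °C; pentane, filter; PhMe, 105 °C; then 10% aq citric acid, THF, rt
Reagents that add atoms: TMSCl, C[Si](C)(C)Cl (silicon is carried only by 13 and 14)
Why: LDA takes the axial H-2 of 12 while TMSCl is already in the flask, so the enolate is trapped on oxygen as cyclic ketene acetal 13, and heating drives a concerted suprafacial [3,3] shift in which sugar C2 (zeylenone C1) bonds to the vinyl terminus C7 (C6), the C5–O5 bond (C4–O) breaks and the alkene moves to C5=C6 (C4=C5), after which mild hydrolysis of silyl ester 14 frees acid 15. The closest known reactions are the Ireland–Claisen rearrangement of 6-vinyl δ-valerolactones to cyclohex-3-enecarboxylic acids, the thermal Claisen carbocyclisation of 6-vinyl glycals and the glycolate Ireland–Claisen rearrangement, which between them cover the ring type, the sugar backbone and the 2-alkoxy ketene acetal. The cyclohexene closes transannularly through a boat-like, bicyclo[2.2.2]octane-shaped transition state with the vinyl group axial, so a six-membered lactone is traded for a six-membered carbocycle that keeps sugar C2–C5 and gains both vinyl carbons. C1, the only new stereocentre, is set by sugar C5, which is consumed: the tether lets the vinyl terminus reach C2 only on the β face that carries it, which leaves the carboxyl carbon cis to the C3 oxygen and the C1 benzyloxy group cis to the C2 benzyloxy group (1R in 15, 1S in 22 by priority change only). The step needs O-silylation to beat E1cB loss of the 3-benzyloxy group, which the internal quench at −100 °C and the pseudo-equatorial, poorly aligned C3–O bond of the enolate should secure, and with one enolisable C–H and one possible [3,3] array no regiochemical choice arises.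

**Step 9**
Reactants: 15 (1R,2S,3R)-1,2-bis(benzyloxy)-3-(4-methoxybenzyloxy)cyclohex-4-ene-1-carboxylic acid
Product: 16 [(1S,2S,3R)-1,2-bis(benzyloxy)-3-(4-methoxybenzyloxy)cyclohex-4-en-1-yl]methanol
Conditions: LiAlH4, THF, 0 °C → reflux; Fieser work-up
Reagents that add atoms: none
Why: Lithium aluminium hydride reduction of the hindered acid to the neopentyl C7 carbinol, with ethers and the isolated alkene inert and no stereocentre involved.

**Step 10**
Reactants: 16 [(1S,2S,3R)-1,2-bis(benzyloxy)-3-(4-methoxybenzyloxy)cyclohex-4-en-1-yl]methanol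
Product: 17 (1R,5S,6S)-5,6-bis(benzyloxy)-5-(hydroxymethyl)cyclohex-2-en-1-ol (zeylenone numbering: 1S,2S,3R; C7-OH and C3-OH free)
Conditions: DDQ, CH2Cl2–pH 7 buffer (18:1), 0 °C
Reagents that add atoms: none
Why: Oxidative PMB cleavage (hydride abstraction from the electron-rich anisyl CH2, then hydrolysis) is far faster than for plain benzyl ethers, and a small excess of DDQ at 0 °C should keep the freed allylic alcohol from further oxidation.

**Step 11**
Reactants: 17 diol with C7-OH and C3-OH free; 18 benzoyl chloride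
Product: 19 [(1S,2S,3R)-3-benzoyloxy-1,2-bis(benzyloxy)cyclohex-4-en-1-yl]methyl benzoate
Conditions: BzCl, pyridine, DMAP (cat.), CH2Cl2, 0 °C → rt
Reagents that add atoms: 18, benzoyl chloride, O=C(Cl)c1ccccc1
Why: DMAP-catalysed acylation esterifies the only two free hydroxyls, so the benzoates land on O7 and O3 while O1 and O2 stay benzylated.

**Step 12**
Reactants: 19 [(1S,2S,3R)-3-benzoyloxy-1,2-bis(benzyloxy)cyclohex-4-en-1-yl]methyl benzoate
Product: 20 6-hydroxy derivative of 19 (allylic alcohol, both C6 epimers)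
Conditions: SeO2, 1,4-dioxane, 100 °C
Reagents that add atoms: selenium dioxide, O=[Se]=O
Why: Riley allylic hydroxylation proceeds by an ene reaction (Se to C4, H from C6) and a [2,3] shift that returns oxygen to C6 and the alkene to C4=C5, while C3–H is switched off by its geminal benzoate, and SeO2 needs an alkene and so spares the four benzylic ether C–H bonds that chromium(VI) or peroxyl-radical oxidants would attack in preference to this electron-poor allylic position; the C6 configuration is of no consequence.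

**Step 13**
Reactants: 20 6-hydroxy derivative of 19
Product: 21 [(1S,2S,3R)-3-benzoyloxy-1,2-bis(benzyloxy)-6-oxocyclohex-4-en-1-yl]methyl benzoate (1,2-di-O-benzylzeylenone)
Conditions: DMP, CH2Cl2, rt
Reagents that add atoms: none
Why: Dess–Martin oxidation converges both C6 epimers on the enone without base that could trigger vinylogous loss of benzoate.

**Step 14**
Reactants: 21 1,2-di-O-benzylzeylenone
Product: 22 zeylenone, [(1S,2S,3R)-3-benzoyloxy-1,2-dihydroxy-6-oxocyclohex-4-en-1-yl]methyl benzoate
Conditions: BCl3, CH2Cl2, −78 °C; H2O quench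
Reagents that add atoms: none
Why: In this Lewis-acid ether cleavage boron binds the ether oxygens and chloride takes the benzyl groups, ionisation at C1, C2 or C3 is suppressed by the adjacent ketone and the electron-poor enone, the benzoates hold at −78 °C, and hydrogenolysis is excluded by the alkene.

**Compound list**

1 | phenyl 1-thio-β-D-glucopyranoside | c1ccc(cc1)S[C@@H]1O[C@H](CO)[C@@H](O)[C@H](O)[C@H]1O | starting material
2 | 4-methoxybenzaldehyde dimethyl acetal | COc1ccc(C(OC)OC)cc1 | starting material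
3 | phenyl 4,6-O-[(R)-4-methoxybenzylidene]-1-thio-β-D-glucopyranoside | c1ccc(cc1)S[C@@H]1O[C@@H]2CO[C@@H](c3ccc(OC)cc3)O[C@H]2[C@H](O)[C@H]1O | intermediate
4 | benzyl bromide | BrCc1ccccc1 | starting material
5 | phenyl 2,3-di-O-benzyl-4,6-O-[(R)-4-methoxybenzylidene]-1-thio-β-D-glucopyranoside | c1ccc(cc1)S[C@@H]1O[C@@H]2CO[C@@H](c3ccc(OC)cc3)O[C@H]2[C@H](OCc2ccccc2)[C@H]1OCc1ccccc1 | intermediate
6 | phenyl 2,3-di-O-benzyl-4-O-(4-methoxybenzyl)-1-thio-β-D-glucopyranoside | c1ccc(cc1)S[C@@H]1O[C@H](CO)[C@@H](OCc2ccc(OC)cc2)[C@H](OCc2ccccc2)[C@H]1OCc1ccccc1 | intermediate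
7 | phenyl 2,3-di-O-benzyl-4-O-(4-methoxybenzyl)-1-thio-β-D-gluco-hexodialdo-1,5-pyranoside | c1ccc(cc1)S[C@@H]1O[C@H](C=O)[C@@H](OCc2ccc(OC)cc2)[C@H](OCc2ccccc2)[C@H]1OCc1ccccc1 | intermediate
8 | methyltriphenylphosphonium bromide | C[P+](c1ccccc1)(c1ccccc1)c1ccccc1.[Br-] | starting material
9 | methylenetriphenylphosphorane | C=P(c1ccccc1)(c1ccccc1)c1ccccc1 | intermediate
10 | phenyl 2,3-di-O-benzyl-6,7-dideoxy-4-O-(4-methoxybenzyl)-1-thio-β-D-gluco-hept-6-enopyranoside | c1ccc(cc1)S[C@@H]1O[C@H](C=C)[C@@H](OCc2ccc(OC)cc2)[C@H](OCc2ccccc2)[C@H]1OCc1ccccc1 | intermediate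
11 | 2,3-di-O-benzyl-6,7-dideoxy-4-O-(4-methoxybenzyl)-D-gluco-hept-6-enopyranose (α/β) | OC1O[C@H](C=C)[C@@H](OCc2ccc(OC)cc2)[C@H](OCc2ccccc2)[C@H]1OCc1ccccc1 | intermediate
12 | 2,3-di-O-benzyl-6,7-dideoxy-4-O-(4-methoxybenzyl)-D-gluco-hept-6-enono-1,5-lactone | O=C1O[C@H](C=C)[C@@H](OCc2ccc(OC)cc2)[C@H](OCc2ccccc2)[C@H]1OCc1ccccc1 | intermediate
13 | trimethylsilyl ketene acetal of 12 (C1(OTMS)=C2(OBn), C3–C5 unchanged) | C[Si](C)(C)OC1=C(OCc2ccccc2)[C@@H](OCc2ccccc2)[C@H](OCc2ccc(OC)cc2)[C@@H](C=C)O1 | intermediate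
14 | trimethylsilyl (1R,2S,3R)-1,2-bis(benzyloxy)-3-(4-methoxybenzyloxy)cyclohex-4-ene-1-carboxylate | C[Si](C)(C)OC(=O)[C@@]1(OCc2ccccc2)CC=C[C@@H](OCc2ccc(OC)cc2)[C@@H]1OCc1ccccc1 | intermediate
15 | (1R,2S,3R)-1,2-bis(benzyloxy)-3-(4-methoxybenzyloxy)cyclohex-4-ene-1-carboxylic acid | OC(=O)[C@@]1(OCc2ccccc2)CC=C[C@@H](OCc2ccc(OC)cc2)[C@@H]1OCc1ccccc1 | intermediate
16 | [(1S,2S,3R)-1,2-bis(benzyloxy)-3-(4-methoxybenzyloxy)cyclohex-4-en-1-yl]methanol | OC[C@@]1(OCc2ccccc2)CC=C[C@@H](OCc2ccc(OC)cc2)[C@@H]1OCc1ccccc1 | intermediate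
17 | (1S,2S,3R)-1,2-bis(benzyloxy)-1-(hydroxymethyl)cyclohex-4-en-3-ol (zeylenone numbering) | OC[C@@]1(OCc2ccccc2)CC=C[C@@H](O)[C@@H]1OCc1ccccc1 | intermediate
18 | benzoyl chloride | O=C(Cl)c1ccccc1 | starting material
19 | [(1S,2S,3R)-3-benzoyloxy-1,2-bis(benzyloxy)cyclohex-4-en-1-yl]methyl benzoate | O=C(OC[C@@]1(OCc2ccccc2)CC=C[C@@H](OC(=O)c2ccccc2)[C@@H]1OCc1ccccc1)c1ccccc1 | intermediate
20 | 6-hydroxy derivative of 19 (both C6 epimers) | O=C(OC[C@@]1(OCc2ccccc2)C(O)C=C[C@@H](OC(=O)c2ccccc2)[C@@H]1OCc1ccccc1)c1ccccc1 | intermediate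
21 | 1,2-di-O-benzylzeylenone | O=C(OC[C@@]1(OCc2ccccc2)C(=O)C=C[C@@H](OC(=O)c2ccccc2)[C@@H]1OCc1ccccc1)c1ccccc1 | intermediate
22 | zeylenone | O=C(OC[C@@]1(O)C(=O)C=C[C@@H](OC(=O)c2ccccc2)[C@@H]1O)c1ccccc1 | target

**Step count**

Total step count: 14. Longest linear sequence: 14 (1 → 22).

**Steps most likely to fail**

Step 8. The lithium enolate may expel the 3-benzyloxy group before silicon arrives, silylation may go to carbon, or the boat barrier may be so high that the ketene acetal decays on heating. The fallback keeps the same [3,3] array but runs it on a neutral enol ether, so no enolate is ever formed.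
- It sets out from 10. One equivalent of mCPBA (CH2Cl2, −78 °C) should give the glycosyl sulfoxide F1.
- Base-induced loss of benzenesulfenate (LDA, THF, −78 °C) should give the 2-benzyloxyglycal F2.
- Thermal Claisen rearrangement of this 6-vinyl glycal (o-dichlorobenzene, sealed tube, about 200–240 °C) should give the quaternary aldehyde F3. It passes through the same boat-like, β-face-bound transition state.
- NaBH4 in MeOH then brings the route back at 16.

Step 12. The ene reaction may be too slow on an alkene flanked by an allylic benzoate. At the temperature needed, benzoyl migration from O7 to the new C6 hydroxyl or slow decomposition may compete. The fallback removes the competing benzylic C–H bonds first, which opens the way to hydrogen-abstraction oxidants.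
- It sets out from 19. BCl3 with pentamethylbenzene (CH2Cl2, −78 °C) should give the cis-diol dibenzoate F4.
- 2,2-Dimethoxypropane with CSA should give the 1,2-acetonide F5.
- CrO3·3,5-dimethylpyrazole (CH2Cl2, −20 °C) or Mn(OAc)3/t-BuOOH should give the enone acetonide F6.
- Aqueous TFA returns to the route at 22.

Step 5. The basic ylide may enolise the aldehyde, which would cause epimerisation at C5 or E1cB loss of the 4-O-PMB group. The fallback replaces olefination by a weakly basic addition followed by elimination (Peterson olefination).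
- It sets out from 7. Me3SiCH2MgCl (THF, −78 °C) should give the β-hydroxysilane F7 as a C6 epimer mixture.
- KH in THF at 0 °C should collapse both epimers to the same terminal alkene, rejoining the route at 10.

**Further compounds**

F1 | step 8 | phenyl 2,3-di-O-benzyl-6,7-dideoxy-4-O-(4-methoxybenzyl)-1-thio-β-D-gluco-hept-6-enopyranoside S-oxide | c1ccc(cc1)S(=O)[C@@H]1O[C@H](C=C)[C@@H](OCc2ccc(OC)cc2)[C@H](OCc2ccccc2)[C@H]1OCc1ccccc1
F2 | step 8 | 1,5-anhydro-2,3-di-O-benzyl-6,7-dideoxy-4-O-(4-methoxybenzyl)-D-arabino-hepta-1,6-dienitol | C1=C(OCc2ccccc2)[C@@H](OCc2ccccc2)[C@H](OCc2ccc(OC)cc2)[C@@H](C=C)O1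
F3 | step 8 | (1R,2S,3R)-1,2-bis(benzyloxy)-3-(4-methoxybenzyloxy)cyclohex-4-ene-1-carbaldehyde | O=C[C@@]1(OCc2ccccc2)CC=C[C@@H](OCc2ccc(OC)cc2)[C@@H]1OCc1ccccc1
F4 | step 12 | [(1S,2S,3R)-3-benzoyloxy-1,2-dihydroxycyclohex-4-en-1-yl]methyl benzoate | O=C(OC[C@@]1(O)CC=C[C@@H](OC(=O)c2ccccc2)[C@@H]1O)c1ccccc1
F5 | step 12 | 1,2-O-isopropylidene derivative of F4 | O=C(OC[C@@]12CC=C[C@@H](OC(=O)c3ccccc3)[C@@H]1OC(C)(C)O2)c1ccccc1
F6 | step 12 | 1,2-O-isopropylidenezeylenone | O=C(OC[C@@]12C(=O)C=C[C@@H](OC(=O)c3ccccc3)[C@@H]1OC(C)(C)O2)c1ccccc1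
F7 | step 5 | phenyl 2,3-di-O-benzyl-7-deoxy-4-O-(4-methoxybenzyl)-1-thio-7-trimethylsilyl-β-D-gluco-heptopyranoside (both C6 epimers) | c1ccc(cc1)S[C@@H]1O[C@H](C(O)C[Si](C)(C)C)[C@@H](OCc2ccc(OC)cc2)[C@H](OCc2ccccc2)[C@H]1OCc1ccccc1
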